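**Strategy.** The 4-quinolone is disconnected across its pyridone ring at C3–C4 and N1–C2. N1, C4 and the benzo ring come from isatoic anhydride carrying a fluoride-labile SEM group on nitrogen. C2, C3 and the whole side chain are the CH3–C(=O) end of a C16 methyl ketone whose tertiary carbinol is masked as a triethylsilyl ether. In one operation the kinetic lithium enolate of the ketone acylates at the anhydride C4 carbonyl, the oxazine ring opens with loss of CO2, and the liberated aryl amine condenses with the ketone carbonyl to close the pyridone ring. A single fluoride step then frees N1–H and the carbinol.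

Key step: step 5

Remark: the target is handled as its 4(1H)-quinolone tautomer and has no stereocentre; methyl 11-bromoundecanoate, LiN(iPr)2 (as a titrated solution) and Bu4NF are taken as purchased.

**Route**

Step 1
Reactants: 1 methyl 11-bromoundecanoate; 2 methylmagnesium bromide
Product: 4 12-bromo-2-methyldodecan-2-ol, via 12-bromododecan-2-one 3 (not isolated)
Conditions: MeMgBr (2.5 equiv), THF, 0 °C → rt; aq NH4Cl
Reagents that add atoms: methylmagnesium bromide (2), C[Mg]Br
Why: Grignard addition: two equivalents of MeMgBr add to the ester through the transient methyl ketone 3 to give the dimethyl carbinol, and the unactivated primary bromide does not couple with the Grignard reagent without a transition-metal catalyst.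

Step 2
Reactants: 4 12-bromo-2-methyldodecan-2-ol; 5 ethyl acetoacetate
Product: 9 14-hydroxy-14-methylpentadecan-2-one, via sodium acetoacetate enolate 6 (not isolated), via alkylated keto ester 7 (not isolated), via keto acid 8 (not isolated)
Conditions: NaOEt, NaI (cat.), EtOH, reflux; then 2 M aq NaOH, rt; then aq HCl to pH 2, 60 °C
Reagents that add atoms: ethyl acetoacetate (5), CCOC(=O)CC(C)=O
Why: Acetoacetic ester synthesis: the stabilised enolate 6 displaces the primary bromide (SN2, iodide-assisted), dilute hydroxide saponifies 7, and the β-keto acid 8 decarboxylates on gentle warming at a pH and temperature that a tertiary alcohol tolerates.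

Step 3
Reactants: 9 14-hydroxy-14-methylpentadecan-2-one
Product: 10 14-methyl-14-[(triethylsilyl)oxy]pentadecan-2-one
Conditions: Et3SiOTf, 2,6-lutidine, CH2Cl2, −78 → 0 °C
Reagents that add atoms: triethylsilyl trifluoromethanesulfonate, CC[Si](CC)(CC)OS(=O)(=O)C(F)(F)F
Why: Silyl triflate silylation: with the weak, hindered base 2,6-lutidine at low temperature the tertiary hydroxyl is silylated much faster than an isolated ketone is converted to a silyl enol ether, as is routine for hindered carbinols in hydroxy ketones.

Step 4
Reactants: 11 isatoic anhydride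
Product: 13 1-{[2-(trimethylsilyl)ethoxy]methyl}-2H-3,1-benzoxazine-2,4(1H)-dione, via sodium salt 12 (not isolated)
Conditions: NaH, DMAc, 0 °C; then SEMCl, 0 °C → rt
Reagents that add atoms: 2-(trimethylsilyl)ethoxymethyl chloride, C[Si](C)(C)CCOCCl
Why: N-Alkylation: the acidic N–H of the anhydride is deprotonated irreversibly and the nitrogen anion 12 is captured at 0 °C by the highly reactive α-chloro ether before ring opening can compete.

Step 5
Reactants: 10 14-methyl-14-[(triethylsilyl)oxy]pentadecan-2-one; 13 1-{[2-(trimethylsilyl)ethoxy]methyl}-2H-3,1-benzoxazine-2,4(1H)-dione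
Product: 17 2-{12-methyl-12-[(triethylsilyl)oxy]tridecyl}-1-{[2-(trimethylsilyl)ethoxy]methyl}quinolin-4(1H)-one, via lithium enolate 14 (not isolated), via ring-opened carbamate salt 15 (not isolated), via aminoaryl diketone 16 (not isolated)
Conditions: 10 (2 equiv), LiN(iPr)2 (2 equiv), THF, −78 °C; then 13 (1 equiv), −78 °C → rt; AcOH, rt
Reagents that add atoms: none
Why: The lithium enolate 14 adds through carbon to the C4 carbonyl of 13, the oxazine ring opens to the N-carboxylate 15, and on acidification the carbamic acid loses CO2 to give the secondary aryl amine 16, whose nitrogen adds to the chain ketone and eliminates water. The closest known reaction type is the condensation of N-alkylisatoic anhydrides with ketone lithium enolates to 1,2-disubstituted 4-quinolones, a Claisen-type C-acylation followed by cyclodehydration to a vinylogous amide. The pyridone ring closes by 6-exo-trig attack of N1 on the ketone carbon (N1–C2) after the intermolecular C3–C4 bond has been made; no stereocentre is created. Enolisation on the CH3 side is secured by irreversible deprotonation with the hindered amide at −78 °C, and attack at C4 is secured because C4 is an aryl ester-type carbonyl whereas C2 is a carbamate carbonyl deactivated by two heteroatom donors. The N-substituent removes the acidic N–H that would otherwise quench the enolate and open the anhydride to an isocyanate. A second equivalent of 14 serves as base for the acidic 1,3-diketone and returns as recoverable 10.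

Step 6
Reactants: 17 2-{12-methyl-12-[(triethylsilyl)oxy]tridecyl}-1-{[2-(trimethylsilyl)ethoxy]methyl}quinolin-4(1H)-one
Product: 19 2-(12-hydroxy-12-methyltridecyl)quinolin-4(1H)-one, via N-SEM carbinol 18 (not isolated)
Conditions: Bu4NF (excess), THF, rt; then H2NCH2CH2NH2, 65 °C; aq NH4Cl
Reagents that add atoms: none
Why: Fluoride-mediated desilylation: the Si–O bond of the silyl ether is cleaved at room temperature, and on heating fluoride attack at the trimethylsilyl group triggers β-fragmentation of the N,O-acetal to ethylene, formaldehyde and the quinolone nitrogen anion, with ethylenediamine trapping formaldehyde so that it cannot add back at N1 or C3.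

**Compound list**

1 | methyl 11-bromoundecanoate | COC(=O)CCCCCCCCCCBr | starting material
2 | methylmagnesium bromide | C[Mg]Br | starting material
3 | 12-bromododecan-2-one | CC(=O)CCCCCCCCCCBr | intermediate
4 | 12-bromo-2-methyldodecan-2-ol | CC(C)(O)CCCCCCCCCCBr | intermediate
5 | ethyl acetoacetate | CCOC(=O)CC(C)=O | starting material
6 | sodium enolate of ethyl acetoacetate (enolate geometry of no consequence) | [Na+].CCOC(=O)C=C(C)[O-] | intermediate
7 | ethyl 2-acetyl-13-hydroxy-13-methyltetradecanoate (racemic at C2) | CCOC(=O)C(C(C)=O)CCCCCCCCCCC(C)(C)O | intermediate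
8 | 2-acetyl-13-hydroxy-13-methyltetradecanoic acid (racemic at C2; sodium salt until acidification) | CC(=O)C(C(O)=O)CCCCCCCCCCC(C)(C)O | intermediate
9 | 14-hydroxy-14-methylpentadecan-2-one | CC(=O)CCCCCCCCCCCC(C)(C)O | intermediate
10 | 14-methyl-14-[(triethylsilyl)oxy]pentadecan-2-one | CC(=O)CCCCCCCCCCCC(C)(C)O[Si](CC)(CC)CC | intermediate
11 | isatoic anhydride (2H-3,1-benzoxazine-2,4(1H)-dione) | O=C1Nc2ccccc2C(=O)O1 | starting material
12 | sodium salt of isatoic anhydride (N-anion) | [Na+].O=C1[N-]c2ccccc2C(=O)O1 | intermediate
13 | 1-{[2-(trimethylsilyl)ethoxy]methyl}-2H-3,1-benzoxazine-2,4(1H)-dione | C[Si](C)(C)CCOCN1C(=O)OC(=O)c2ccccc21 | intermediate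
14 | lithium 14-methyl-14-[(triethylsilyl)oxy]pentadec-1-en-2-olate (terminal enolate of 10) | [Li]OC(=C)CCCCCCCCCCCC(C)(C)O[Si](CC)(CC)CC | intermediate
15 | ring-opened adduct as dilithium salt: lithium N-aryl-N-SEM carbamate bearing the lithium enolate of the ortho 1,3-diketone side chain (enolate geometry of no consequence) | [Li+].[Li+].[O-]C(=O)N(COCC[Si](C)(C)C)c1ccccc1C(=O)C=C([O-])CCCCCCCCCCCC(C)(C)O[Si](CC)(CC)CC | intermediate
16 | 15-methyl-15-[(triethylsilyl)oxy]-1-[2-({[2-(trimethylsilyl)ethoxy]methyl}amino)phenyl]hexadecane-1,3-dione | C[Si](C)(C)CCOCNc1ccccc1C(=O)CC(=O)CCCCCCCCCCCC(C)(C)O[Si](CC)(CC)CC | intermediate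
17 | 2-{12-methyl-12-[(triethylsilyl)oxy]tridecyl}-1-{[2-(trimethylsilyl)ethoxy]methyl}quinolin-4(1H)-one | CC[Si](CC)(CC)OC(C)(C)CCCCCCCCCCCc1cc(=O)c2ccccc2n1COCC[Si](C)(C)C | intermediate
18 | 2-(12-hydroxy-12-methyltridecyl)-1-{[2-(trimethylsilyl)ethoxy]methyl}quinolin-4(1H)-one | CC(C)(O)CCCCCCCCCCCc1cc(=O)c2ccccc2n1COCC[Si](C)(C)C | intermediate
19 | 2-(12-hydroxy-12-methyltridecyl)quinolin-4(1H)-one | CC(C)(O)CCCCCCCCCCCc1cc(=O)c2ccccc2[nH]1 | target

**Step count**

Total: 6 steps. Longest linear sequence: 5 steps (steps 1, 2, 3, 5, 6); step 4 is a one-step branch.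

**Steps most likely to fail**

1. Step 5 (key step). What may go wrong:
- proton transfer from the newly formed, more acidic 1,3-diketone to unreacted enolate, so that conversion stalls;
- partial deprotonation on the CH2 side of the ketone, leading to the regioisomeric 3-alkyl-2-methyl ring;
- addition at the carbamate carbonyl instead of C4;
- loss of the N,O-acetal before ring closure, which is harmless because the resulting N–H quinolone silyl ether is also converted to 19 under the conditions of step 6.

Fallback: the anhydride is left aside and the sequence sets out from ketone 10. Its kinetic lithium enolate (LiN(SiMe3)2, THF, −78 °C, two equivalents) is C-acylated with 2-nitrobenzoyl chloride to give 15-methyl-1-(2-nitrophenyl)-15-[(triethylsilyl)oxy]hexadecane-1,3-dione F1. Reduction of the nitro group with iron powder and NH4Cl in aqueous ethanol at 70 °C gives the aniline, which closes spontaneously to 2-{12-methyl-12-[(triethylsilyl)oxy]tridecyl}quinolin-4(1H)-one F2. Bu4NF in THF then removes the silyl ether, and the route is rejoined at the target 19.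

2. Step 6. What may go wrong: incomplete fragmentation of the N,O-acetal, with arrest at the N-hydroxymethyl stage, or re-addition of released formaldehyde at C3 of the electron-rich quinolone.

Fallback: a nitrogen-unprotected Conrad–Limpach construction that sets out from bromo alcohol 4. The dianion of ethyl acetoacetate (NaH, then n-BuLi, THF, 0 °C, used in excess so that one equivalent is spent on the hydroxyl proton) is alkylated at its terminal carbon by 4 to give ethyl 15-hydroxy-15-methyl-3-oxohexadecanoate F3. Condensation with aniline (cat. AcOH, 4 Å molecular sieves, toluene) gives ethyl (2Z)-15-hydroxy-15-methyl-3-(phenylamino)hexadec-2-enoate F4. Brief heating in Ph2O at 250 °C closes the pyridone ring onto the arene with loss of ethanol and rejoins the route at the target 19.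

3. Step 4. What may go wrong: ring opening of the anhydride anion (through the isocyanate) and self-condensation before alkylation, alkylation on oxygen instead of nitrogen, or hydrolysis of the product during work-up.

Fallback: this sequence does not set out from a numbered compound; commercial isatin (O=C1Nc2ccccc2C1=O) takes the place of 11. N-Alkylation with SEMCl (K2CO3, DMF, rt) gives 1-{[2-(trimethylsilyl)ethoxy]methyl}-1H-indole-2,3-dione F5. Baeyer–Villiger oxidation with mCPBA in CH2Cl2 inserts oxygen between C2 and C3 and rejoins the route at 13.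

**Further compounds**

F1 | step 5 | 15-methyl-1-(2-nitrophenyl)-15-[(triethylsilyl)oxy]hexadecane-1,3-dione | O=C(CC(=O)CCCCCCCCCCCC(C)(C)O[Si](CC)(CC)CC)c1ccccc1[N+](=O)[O-]
F2 | step 5 | 2-{12-methyl-12-[(triethylsilyl)oxy]tridecyl}quinolin-4(1H)-one | CC[Si](CC)(CC)OC(C)(C)CCCCCCCCCCCc1cc(=O)c2ccccc2[nH]1
F3 | step 6 | ethyl 15-hydroxy-15-methyl-3-oxohexadecanoate | CCOC(=O)CC(=O)CCCCCCCCCCCC(C)(C)O
F4 | step 6 | ethyl (2Z)-15-hydroxy-15-methyl-3-(phenylamino)hexadec-2-enoate | CCOC(=O)/C=C(\Nc1ccccc1)CCCCCCCCCCCC(C)(C)O
F5 | step 4 | 1-{[2-(trimethylsilyl)ethoxy]methyl}-1H-indole-2,3-dione | C[Si](C)(C)CCOCN1C(=O)C(=O)c2ccccc21
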